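**Retrosynthetic overview**
- The target is reached by debenzylation, succinylation and PMB removal from (3R)-5,8-bis(benzyloxy)-3-[(4S)-4-(PMB-oxy)pentyl]isochroman-1-one.
- Key disconnection: the C4–C4a and C1–C8a bonds of the lactone ring (ring B) are cut together. This gives 3,6-bis(benzyloxy)benzyne and an α-silyl β-lactone; forward, fluoride triggers formal insertion of the aryne into the C(acyl)–C(α) bond of the oxetan-2-one.
- Enabling feature: the four non-aromatic atoms of ring B, C4–C3–O2–C1(=O), are a β-lactone once C4 and C1 are joined, with C3 as its only stereocentre. Ring A is a para-hydroquinone whose oxygens at C5 and C8 flank C4a and C8a as mirror images, so the aryne is symmetric and insertion has no regiochemistry.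
- The β-lactone comes from (S)-5-(PMB-oxy)hexanal by asymmetric ketene–aldehyde [2+2] cycloaddition, and the aldehyde from (S)-propylene oxide. The 2-silylaryl triflate comes from 2,5-dihydroxybenzaldehyde.
- Ring order: ring A is bought as a benzene ring; the oxetanone is made in step 4 and expanded onto ring A to ring B in step 11.

Key step: step 11

Assumption: read from the SMILES, the target is the (3R)-lactone with an (S)-configured side-chain carbinol carbon, and the hemisuccinate is wanted as the free acid.

**Route**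

Step 1
Reactants: 1 (S)-propylene oxide; 2 but-3-enylmagnesium bromide
Product: 3 (2S)-hept-6-en-2-ol
Conditions: CuI (10 mol%), THF, −30 °C to 0 °C; then aq. NH4Cl
Reagents that add atoms: none
Why: Copper-catalysed SN2 opening of a terminal epoxide by a Grignard reagent at the unsubstituted carbon; the stereocentre of 1 is not touched and becomes the (S)-carbinol carbon of the side chain.

Step 2
Reactants: 3 (2S)-hept-6-en-2-ol
Product: 4 1-({[(2S)-hept-6-en-2-yl]oxy}methyl)-4-methoxybenzene
Conditions: NaH, 4-methoxybenzyl chloride, Bu4NI (cat.), THF/DMF, 0 °C to rt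
Reagents that add atoms: 4-methoxybenzyl chloride, COc1ccc(CCl)cc1
Why: Williamson ether synthesis; the PMB ether should withstand the Lewis acid, amide base and fluoride of steps 4, 5 and 11 and can later be removed beside aryl benzyl ethers.

Step 3
Reactants: 4 1-({[(2S)-hept-6-en-2-yl]oxy}methyl)-4-methoxybenzene
Product: 6 (5S)-5-[(4-methoxybenzyl)oxy]hexanal, via diol 5 (not isolated)
Conditions: OsO4 (2 mol%), NaIO4 (4 equiv), 2,6-lutidine, dioxane/H2O, rt
Reagents that add atoms: sodium periodate, [Na+].[O-]I(=O)(=O)=O (oxygen source, relayed by catalytic osmium tetroxide, O=[Os](=O)(=O)=O)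
Why: Lemieux–Johnson oxidative cleavage (dihydroxylation, then periodate glycol cleavage) of the terminal alkene, chosen over ozonolysis to spare the electron-rich PMB ring.

Step 4
Reactants: 6 (5S)-5-[(4-methoxybenzyl)oxy]hexanal; 7 acetyl bromide
Product: 9 (4R)-4-{(4S)-4-[(4-methoxybenzyl)oxy]pentyl}oxetan-2-one, via ketene 8 (not isolated)
Conditions: i-Pr2NEt, MeAl[(TfNCH(i-Pr)CH2)2NBn] (10 mol%, from AlMe3 and the valine-derived triamine bis(triflamide), ligand antipode chosen for 4R), CH2Cl2, −50 °C
Reagents that add atoms: none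
Why: Catalytic asymmetric acyl halide–aldehyde cyclocondensation, a Lewis acid-catalysed ketene–aldehyde [2+2] cycloaddition in which the chiral aluminium triamine complex selects the aldehyde face and so sets C4 of the oxetanone (the later C3), the remote (S) centre not being expected to interfere.

Step 5
Reactants: 9 (4R)-4-{(4S)-4-[(4-methoxybenzyl)oxy]pentyl}oxetan-2-one
Product: 11 (3R,4R)-4-{(4S)-4-[(4-methoxybenzyl)oxy]pentyl}-3-(trimethylsilyl)oxetan-2-one, via lithium enolate 10 (not isolated)
Conditions: LiN(i-Pr)2 (1.1 equiv) added to 9 and Me3SiCl (3 equiv), THF, −78 °C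
Reagents that add atoms: chlorotrimethylsilane, C[Si](C)(C)Cl
Why: β-Lactone enolates persist at −78 °C because β-elimination is stereoelectronically blocked in the four-membered ring and they are silylated at carbon, here by TMSCl present from the start (in situ quench) and anti to the C4 chain; the new C3 centre is erased in step 11.

Step 6
Reactants: 12 2,5-dihydroxybenzaldehyde
Product: 13 2,5-bis(benzyloxy)benzaldehyde
Conditions: BnBr (2.3 equiv), K2CO3, DMF, 60 °C
Reagents that add atoms: benzyl bromide, BrCc1ccccc1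
Why: Williamson O-benzylation of both phenols.

Step 7
Reactants: 13 2,5-bis(benzyloxy)benzaldehyde
Product: 15 2,5-bis(benzyloxy)phenol, via aryl formate 14 (not isolated)
Conditions: mCPBA, CH2Cl2, 0 °C to rt; then K2CO3 (cat.), MeOH, rt
Reagents that add atoms: 3-chloroperoxybenzoic acid, OOC(=O)c1cccc(Cl)c1
Why: Baeyer–Villiger (Dakin-type) oxidation of an electron-rich benzaldehyde with aryl migration to the formate, followed by methanolysis.

Step 8
Reactants: 15 2,5-bis(benzyloxy)phenol
Product: 16 2,5-bis(benzyloxy)phenyl N-isopropylcarbamate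
Conditions: i-PrNCO, Et3N (cat.), CH2Cl2, rt
Reagents that add atoms: isopropyl isocyanate, CC(C)N=C=O
Why: Base-catalysed addition of the phenol to the isocyanate gives the carbamate that directs step 9 and is cleaved under mild base in step 10.

Step 9
Reactants: 16 2,5-bis(benzyloxy)phenyl N-isopropylcarbamate
Product: 20 3,6-bis(benzyloxy)-2-(trimethylsilyl)phenyl N-isopropylcarbamate, via N-silyl carbamate 17 (not isolated), via aryllithium 18 (not isolated), via bis-silyl carbamate 19 (not isolated)
Conditions: t-BuMe2SiOTf, TMEDA, Et2O, 0 °C to rt; n-BuLi, TMEDA, −78 °C; Me3SiCl, −78 °C to rt; aq. NaHSO4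
Reagents that add atoms: chlorotrimethylsilane, C[Si](C)(C)Cl; tert-butyldimethylsilyl triflate, CC(C)(C)[Si](C)(C)OS(=O)(=O)C(F)(F)F (its silyl group is present in 17 to 19 only)
Why: Directed ortho-metalation after in situ N-silylation; the only free ortho position lies between the carbamate and a benzyloxy group, so both direct the lithiation there, and TMSCl traps the aryllithium.

Step 10
Reactants: 20 3,6-bis(benzyloxy)-2-(trimethylsilyl)phenyl N-isopropylcarbamate
Product: 22 3,6-bis(benzyloxy)-2-(trimethylsilyl)phenyl trifluoromethanesulfonate, via silylphenol 21 (not isolated)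
Conditions: DBU, Et2NH, MeCN, 40 °C; then PhNTf2, rt
Reagents that add atoms: N-phenylbis(trifluoromethanesulfonimide), O=S(=O)(N(c1ccccc1)S(=O)(=O)C(F)(F)F)C(F)(F)F
Why: E1cB cleavage of the N–H carbamate by DBU (the isocyanate is scavenged by Et2NH) and O-triflation of the phenoxide in the same flask, the usual way to 2-silylaryl triflates.

Step 11
Reactants: 11 (3R,4R)-4-{(4S)-4-[(4-methoxybenzyl)oxy]pentyl}-3-(trimethylsilyl)oxetan-2-one; 22 3,6-bis(benzyloxy)-2-(trimethylsilyl)phenyl trifluoromethanesulfonate
Product: 28 (3R)-5,8-bis(benzyloxy)-3-{(4S)-4-[(4-methoxybenzyl)oxy]pentyl}isochroman-1-one, via aryne 23 (not isolated), via potassium enolate 24 (not isolated), via aryl anion 25 (not isolated), via benzocyclobutenoxide 26 (not isolated), via benzylic anion 27 (not isolated)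
Conditions: KF (5 equiv), 18-crown-6 (5 equiv), THF, 0 °C, 11 and 22 (1.3 equiv) added together over 3 h; then AcOH, 0 °C
Reagents that add atoms: none
Why: Proposed new method: fluoride strips both silyl groups, giving aryne 23 (1,2-elimination from 22) and enolate 24 (C–Si cleavage next to the lactone carbonyl) side by side; C-arylation of 24 makes the C4–C4a bond and leaves aryl anion 25, which adds 4-exo-trig to the strained, anhydride-like lactone carbonyl to make the C1–C8a bond (benzocyclobutenoxide 26), and Grob-type cleavage of the C1–C4 bond shared by the two four-membered rings releases the o-toluate-type anion 27, which AcOH protonates. The closest known reaction type is the acyl-alkylation of arynes, the formal insertion of an aryne into the C(acyl)–C(alpha) sigma bond of beta-keto esters and malonates, which expands cyclic substrates by two atoms; it is not known for a beta-lactone or for an enolate without a second acceptor group, and the alpha-silyl group is the traceless stand-in for that group. Ring B closes by two-atom ring expansion of the oxetan-2-one (4-exo-trig closure onto C1, then opening of the fused bond), driven by the loss of the strain of two four-membered rings and by the stabilised leaving carbanion. No stereocentre is formed: C3 of 28 is C4 of 11, none of its bonds is broken in any intermediate (also not if 26 opens at C1–O2 to a benzocyclobutenone alkoxide that closes again), and the silyl-bearing centre of 11 is erased. Regioselectivity is not needed because 23 has a mirror plane through its triple bond, a consequence of the C5/C8 para-dioxygenation; what is needed is C- over O-arylation, capture of 24 by 23 ahead of protonation or Claisen self-acylation (dry fluoride, slow co-addition, excess 22), and a cold acid quench of 27 before beta-elimination of the carboxylate can open the lactone.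

Step 12
Reactants: 28 (3R)-5,8-bis(benzyloxy)-3-{(4S)-4-[(4-methoxybenzyl)oxy]pentyl}isochroman-1-one
Product: 29 (3R)-5,8-bis(benzyloxy)-3-[(4S)-4-hydroxypentyl]isochroman-1-one
Conditions: DDQ (1.3 equiv), CH2Cl2/pH 7 phosphate buffer, 0 °C to rt
Reagents that add atoms: none
Why: Oxidative PMB ether cleavage by DDQ through the benzylic oxocarbenium ion; the plain benzyl ethers on the acyl-deactivated ring should be left intact.

Step 13
Reactants: 29 (3R)-5,8-bis(benzyloxy)-3-[(4S)-4-hydroxypentyl]isochroman-1-one; 30 succinic anhydride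
Product: 31 4-({(2S)-5-[(3R)-5,8-bis(benzyloxy)-1-oxoisochroman-3-yl]pentan-2-yl}oxy)-4-oxobutanoic acid
Conditions: DMAP (0.2 equiv), pyridine, CH2Cl2, rt; 1 M HCl wash
Reagents that add atoms: none
Why: DMAP-catalysed ring opening of the anhydride by the secondary alcohol; both phenols are still benzylated, so only one hydroxyl group can be acylated.

Step 14
Reactants: 31 4-({(2S)-5-[(3R)-5,8-bis(benzyloxy)-1-oxoisochroman-3-yl]pentan-2-yl}oxy)-4-oxobutanoic acid
Product: 32 Aspergimarin B
Conditions: H2 (1 atm), Pd/C (10 wt%), EtOAc, rt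
Reagents that add atoms: none
Why: Hydrogenolysis of the two aryl benzyl ethers over palladium on carbon; the lactone, the alkyl ester and the acid are inert and no stereocentre is benzylic.

**Compound list**

1 | (S)-propylene oxide | C[C@H]1CO1 | starting material
2 | but-3-enylmagnesium bromide | C=CCC[Mg]Br | starting material
3 | (2S)-hept-6-en-2-ol | C[C@H](O)CCCC=C | intermediate
4 | 1-({[(2S)-hept-6-en-2-yl]oxy}methyl)-4-methoxybenzene | C[C@H](OCc1ccc(OC)cc1)CCCC=C | intermediate
5 | (6S)-6-[(4-methoxybenzyl)oxy]heptane-1,2-diol (both C2 epimers) | C[C@H](OCc1ccc(OC)cc1)CCCC(O)CO | intermediate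
6 | (5S)-5-[(4-methoxybenzyl)oxy]hexanal | C[C@H](OCc1ccc(OC)cc1)CCCC=O | intermediate
7 | acetyl bromide | CC(=O)Br | starting material
8 | ketene | C=C=O | intermediate
9 | (4R)-4-{(4S)-4-[(4-methoxybenzyl)oxy]pentyl}oxetan-2-one | C[C@H](OCc1ccc(OC)cc1)CCC[C@@H]1CC(=O)O1 | intermediate
10 | lithium enolate of 9 | [Li+].[O-]C1=C[C@@H](CCC[C@H](C)OCc2ccc(OC)cc2)O1 | intermediate
11 | (3R,4R)-4-{(4S)-4-[(4-methoxybenzyl)oxy]pentyl}-3-(trimethylsilyl)oxetan-2-one (trans) | C[C@H](OCc1ccc(OC)cc1)CCC[C@@H]1[C@@H]([Si](C)(C)C)C(=O)O1 | intermediate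
12 | 2,5-dihydroxybenzaldehyde | O=Cc1cc(O)ccc1O | starting material
13 | 2,5-bis(benzyloxy)benzaldehyde | O=Cc1cc(OCc2ccccc2)ccc1OCc1ccccc1 | intermediate
14 | 2,5-bis(benzyloxy)phenyl formate | O=COc1cc(OCc2ccccc2)ccc1OCc1ccccc1 | intermediate
15 | 2,5-bis(benzyloxy)phenol | Oc1cc(OCc2ccccc2)ccc1OCc1ccccc1 | intermediate
16 | 2,5-bis(benzyloxy)phenyl N-isopropylcarbamate | CC(C)NC(=O)Oc1cc(OCc2ccccc2)ccc1OCc1ccccc1 | intermediate
17 | 2,5-bis(benzyloxy)phenyl N-(tert-butyldimethylsilyl)-N-isopropylcarbamate | CC(C)N(C(=O)Oc1cc(OCc2ccccc2)ccc1OCc1ccccc1)[Si](C)(C)C(C)(C)C | intermediate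
18 | 6-lithio derivative of 17 (lithium between the carbamate and a benzyloxy group) | CC(C)N(C(=O)Oc1c([Li])c(OCc2ccccc2)ccc1OCc1ccccc1)[Si](C)(C)C(C)(C)C | intermediate
19 | 3,6-bis(benzyloxy)-2-(trimethylsilyl)phenyl N-(tert-butyldimethylsilyl)-N-isopropylcarbamate | CC(C)N(C(=O)Oc1c([Si](C)(C)C)c(OCc2ccccc2)ccc1OCc1ccccc1)[Si](C)(C)C(C)(C)C | intermediate
20 | 3,6-bis(benzyloxy)-2-(trimethylsilyl)phenyl N-isopropylcarbamate | CC(C)NC(=O)Oc1c([Si](C)(C)C)c(OCc2ccccc2)ccc1OCc1ccccc1 | intermediate
21 | 3,6-bis(benzyloxy)-2-(trimethylsilyl)phenol | Oc1c([Si](C)(C)C)c(OCc2ccccc2)ccc1OCc1ccccc1 | intermediate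
22 | 3,6-bis(benzyloxy)-2-(trimethylsilyl)phenyl trifluoromethanesulfonate | C[Si](C)(C)c1c(OCc2ccccc2)ccc(OCc2ccccc2)c1OS(=O)(=O)C(F)(F)F | intermediate
23 | 3,6-bis(benzyloxy)benzyne | C(c1ccccc1)OC1=CC=C(OCc2ccccc2)C#C1 | intermediate
24 | potassium enolate of 9 | [K+].[O-]C1=C[C@@H](CCC[C@H](C)OCc2ccc(OC)cc2)O1 | intermediate
25 | potassium 3,6-bis(benzyloxy)-2-[(2R,3R)-2-{(4S)-4-[(4-methoxybenzyl)oxy]pentyl}-4-oxooxetan-3-yl]benzenide | [K+].C[C@H](OCc1ccc(OC)cc1)CCC[C@@H]1[C@@H](c2c(OCc3ccccc3)ccc(OCc3ccccc3)[c-]2)C(=O)O1 | intermediate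
26 | potassium alkoxide of the benzocyclobutenol fused to the oxetane along the C1–C4 bond (2-oxabicyclo[2.2.0]hexane core, cis ring fusion) | [K+].[O-][C@]12O[C@H](CCC[C@H](C)OCc3ccc(OC)cc3)[C@H]1c1c(OCc3ccccc3)ccc(OCc3ccccc3)c12 | intermediate
27 | potassium salt of the C4 carbanion of 28 | [K+].O=C1O[C@H](CCC[C@H](C)OCc2ccc(OC)cc2)[CH-]c2c(OCc3ccccc3)ccc(OCc3ccccc3)c12 | intermediate
28 | (3R)-5,8-bis(benzyloxy)-3-{(4S)-4-[(4-methoxybenzyl)oxy]pentyl}isochroman-1-one | C[C@H](OCc1ccc(OC)cc1)CCC[C@@H]1Cc2c(OCc3ccccc3)ccc(OCc3ccccc3)c2C(=O)O1 | intermediate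
29 | (3R)-5,8-bis(benzyloxy)-3-[(4S)-4-hydroxypentyl]isochroman-1-one | C[C@H](O)CCC[C@@H]1Cc2c(OCc3ccccc3)ccc(OCc3ccccc3)c2C(=O)O1 | intermediate
30 | succinic anhydride | O=C1CCC(=O)O1 | starting material
31 | 4-({(2S)-5-[(3R)-5,8-bis(benzyloxy)-1-oxoisochroman-3-yl]pentan-2-yl}oxy)-4-oxobutanoic acid | C[C@@H](CCC[C@@H]1Cc2c(OCc3ccccc3)ccc(OCc3ccccc3)c2C(=O)O1)OC(=O)CCC(=O)O | intermediate
32 | Aspergimarin B, 4-({(2S)-5-[(3R)-5,8-dihydroxy-1-oxoisochroman-3-yl]pentan-2-yl}oxy)-4-oxobutanoic acid | C[C@@H](CCC[C@@H]1Cc2c(O)ccc(O)c2C(=O)O1)OC(=O)CCC(=O)O | target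

**Step count**

Total: 14 steps. Longest linear sequence: 9 steps (steps 1 to 5 and 11 to 14; the aryne branch, steps 6 to 10 and 11 to 14, is equally long).

**Steps most likely to fail**

1. Step 11 (Proposed new method). Three processes could defeat it:
   - protonation or Claisen-type self-acylation of the lactone enolate before it meets the aryne;
   - proton transfer within the aryl anion, which would stop at plain α-arylation without insertion;
   - ring opening of the C4 anion by β-elimination of the carboxylate, or its second arylation, before the quench.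

   Fallback with known chemistry: it sets out from alkene 4 and aldehyde 13 and comes back at 28, so that steps 4, 5 and 8 to 10 are not needed. Epoxidation of 4 (mCPBA, CH2Cl2) should give 2-{(4S)-4-[(4-methoxybenzyl)oxy]pentyl}oxirane F1 as a mixture of oxirane epimers. Hydrolytic kinetic resolution with (R,R)-(salen)Co(OAc) and 0.55 equiv of water, the catalyst antipode expected to hydrolyse the 2S epimer, should leave the (2R)-oxirane F2. Pinnick oxidation of 13 (NaClO2, NaH2PO4, 2-methyl-2-butene) should give 2,5-bis(benzyloxy)benzoic acid F3, and coupling with diethylamine (EDC, HOBt) 2,5-bis(benzyloxy)-N,N-diethylbenzamide F4. Amide-directed ortho-lithiation (s-BuLi, TMEDA, THF, −78 °C) at the position between the amide and a benzyloxy group should give aryllithium F5. In the presence of BF3·OEt2 it should open F2 at the CH2 terminus to hydroxy amide F6. Acid-catalysed lactonisation (camphorsulfonic acid, toluene, 80 °C) with loss of diethylamine should then give 28. The C3 configuration would come from the resolved epoxide, whose C–O bond is not touched.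

2. Step 5. Self-acylation or ring opening of the α-unsubstituted lactone enolate may compete with its silylation, and double silylation is possible.

   Fallback: it sets out from aldehyde 6 and comes back at 11, replacing steps 4 and 5 and avoiding any strong-base enolisation of the lactone. C-silylation of ethoxyacetylene (n-BuLi, Me3SiCl) should give 1-ethoxy-2-(trimethylsilyl)acetylene F7, and its thermolysis (120 °C, retro-ene loss of ethylene) (trimethylsilyl)ketene F8. Lewis acid-catalysed [2+2] cycloaddition of F8 with 6 (MeAl[TfNCH(Ph)CH(Ph)NTf], antipode chosen for 4R, CH2Cl2, −78 °C) should give the α-silyl β-lactone directly, as 11 together with its C3 epimer F9. Both release the same enolate in step 11. The weaker point of this variant is expected to be lower face selectivity at C4.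

3. Step 9. Deprotonation at a benzylic OCH2 group with 1,2-Wittig rearrangement, or anionic ortho-Fries migration of the carbamate, may compete with clean ring lithiation.

   Fallback: it sets out from phenol 15 and comes back at 22, replacing steps 8 to 10 by a halogen–metal exchange route. Ortho-selective bromination (NBS, i-Pr2NH cat., CH2Cl2) should give 3,6-bis(benzyloxy)-2-bromophenol F10, and O-silylation (hexamethyldisilazane, THF, 70 °C) [3,6-bis(benzyloxy)-2-bromophenoxy]trimethylsilane F11. Bromine–lithium exchange (n-BuLi, THF, −100 °C) is far faster than deprotonation of a benzyl ether. It should trigger the O-to-C silyl shift (retro-Brook rearrangement) to lithium 3,6-bis(benzyloxy)-2-(trimethylsilyl)phenoxide F12, which is triflated in the same flask (Tf2O) to 22.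

Further compounds
F1 | step 11 | 2-{(4S)-4-[(4-methoxybenzyl)oxy]pentyl}oxirane (both oxirane epimers) | C[C@H](OCc1ccc(OC)cc1)CCCC1CO1
F2 | step 11 | (2R)-2-{(4S)-4-[(4-methoxybenzyl)oxy]pentyl}oxirane | C[C@H](OCc1ccc(OC)cc1)CCC[C@@H]1CO1
F3 | step 11 | 2,5-bis(benzyloxy)benzoic acid | OC(=O)c1cc(OCc2ccccc2)ccc1OCc1ccccc1
F4 | step 11 | 2,5-bis(benzyloxy)-N,N-diethylbenzamide | CCN(CC)C(=O)c1cc(OCc2ccccc2)ccc1OCc1ccccc1
F5 | step 11 | 3,6-bis(benzyloxy)-2-(diethylcarbamoyl)phenyllithium | CCN(CC)C(=O)c1c([Li])c(OCc2ccccc2)ccc1OCc1ccccc1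
F6 | step 11 | 3,6-bis(benzyloxy)-N,N-diethyl-2-{(2R,6S)-2-hydroxy-6-[(4-methoxybenzyl)oxy]heptyl}benzamide | CCN(CC)C(=O)c1c(C[C@H](O)CCC[C@H](C)OCc2ccc(OC)cc2)c(OCc2ccccc2)ccc1OCc1ccccc1
F7 | step 5 | 1-ethoxy-2-(trimethylsilyl)acetylene | CCOC#C[Si](C)(C)C
F8 | step 5 | (trimethylsilyl)ketene | C[Si](C)(C)C=C=O
F9 | step 5 | (3S,4R)-4-{(4S)-4-[(4-methoxybenzyl)oxy]pentyl}-3-(trimethylsilyl)oxetan-2-one (cis, C3 epimer of 11) | C[C@H](OCc1ccc(OC)cc1)CCC[C@@H]1[C@H]([Si](C)(C)C)C(=O)O1
F10 | step 9 | 3,6-bis(benzyloxy)-2-bromophenol | Oc1c(Br)c(OCc2ccccc2)ccc1OCc1ccccc1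
F11 | step 9 | [3,6-bis(benzyloxy)-2-bromophenoxy]trimethylsilane | C[Si](C)(C)Oc1c(Br)c(OCc2ccccc2)ccc1OCc1ccccc1
F12 | step 9 | lithium 3,6-bis(benzyloxy)-2-(trimethylsilyl)phenoxide | [Li+].[O-]c1c([Si](C)(C)C)c(OCc2ccccc2)ccc1OCc1ccccc1
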